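**Plan**
1. Retrosynthetic cuts: first the C2 propionate and the C13/C14 acetates; then the butenolide (C7–O–C19(=O)–C17(C18)=C8) back to a C7 alcohol with an isopropenyl group (C17, C18, C19) on C8; then the C7–C8 bond of the ten-membered ring (C1–C10) by a retro-[2,3]-Wittig shift to a thirteen-membered bis-allylic ether C7–O–C19.
2. Enabling feature: C7 (lactone O–CH) and C8 (butenolide carbon carrying C17/C18/C19) are adjacent atoms of the ten-membered ring, so the butenolide is a masked homoallylic alcohol plus isopropenyl group, which is the product pattern of a [2,3]-Wittig shift.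
3. Further cuts: ether O–C7 (Williamson), C4–C5 (B-alkyl Suzuki), C8–C9 (Negishi), C2–C3 (vinyl addition), and the cyclohexene (C1, C10–C14) by a Diels–Alder reaction forming C1–C14 and C10–C11.
4. Forward order: cyclohexene ring, then the C1 and C10 arms, then the thirteen-membered ether ring, its contraction to the ten-membered carbocycle, and last the butenolide ring.
5. Stereochemistry: C1, C10 and C14 from a catalytic asymmetric endo Diels–Alder reaction; C13 by hydroxyl-directed epoxidation and selenoxide transposition; C2 by CBS reduction; Z-C5=C6 from a (Z)-vinyl iodide; C7 from the ring-contraction transition state.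

Key step: step 19

Numbering: atom labels C1–C19 are those of the target skeleton (C1 quaternary fusion carbon, C2 propionyloxy CH, C3/C4 CH2, C5=C6, C7 lactone O–CH, C8=C17, C18 methyl on C17, C19 lactone carbonyl, C9 CH2, C10 fusion CH, C11=C12, C13/C14 acetoxy CH).
Assumption 1: the oxazaborolidinium catalyst derived from (S)-diphenylprolinol is taken to shield the enal face that leads to adduct 4; if the sense proves opposite, the mirror-image catalyst is used and nothing else changes.
Assumption 2: ethyl (E)-3-iodo-2-methylprop-2-enoate (17) is treated as a catalogue compound.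

Step 1
Reactants: 1 (E)-pent-2-enal
Product: 2 (1E,3E)-1-(triethylsilyloxy)penta-1,3-diene
Conditions: Et3SiOTf, Et3N, Et2O, 0 °C to rt
Reagents that add atoms: triethylsilyl trifluoromethanesulfonate, CC[Si](CC)(CC)OS(=O)(=O)C(F)(F)F
Why: O-silylation and γ-deprotonation of the enal (silyl dienol ether formation) should give the 1-silyloxydiene, of which only the E,E isomer can adopt the s-cis form needed in step 2.

Step 2
Reactants: 2 (1E,3E)-1-(triethylsilyloxy)penta-1,3-diene; 3 ethyl (E)-3-methyl-4-oxobut-2-enoate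
Product: 4 ethyl (1R,2S,5R,6S)-6-formyl-2,6-dimethyl-5-(triethylsilyloxy)cyclohex-3-ene-1-carboxylate
Conditions: (S)-1-(o-tolyl)-3,3-diphenyl-tetrahydropyrrolo[1,2-c][1,3,2]oxazaborole (20 mol %), HNTf2 (16 mol %), CH2Cl2, −78 °C
Reagents that add atoms: none
Why: Catalytic asymmetric Diels–Alder reaction in which the boron Lewis acid binds the formyl group, so the silyloxy terminus (C14) bonds to C1 and the methyl-bearing terminus (C11) to C10, the formyl group sits endo (cis to OSiEt3 and to the C11 methyl), the E dienophile keeps CHO and CO2Et trans, and the shielded enal face fixes C1, C10 and C14 in absolute terms.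

Step 3
Reactants: 4 ethyl (1R,2S,5R,6S)-6-formyl-2,6-dimethyl-5-(triethylsilyloxy)cyclohex-3-ene-1-carboxylate
Product: 5 vinyl carbinol (compound 4 with CHO converted to CH(OH)CH=CH2; both C2 epimers)
Conditions: CH2=CHMgBr (1.2 equiv), THF, −78 °C, cold NH4Cl quench
Reagents that add atoms: vinylmagnesium bromide, C=C[Mg]Br
Why: Grignard addition should be selective for the aldehyde over the ethyl ester at −78 °C, and the C2 epimer ratio is irrelevant because C2 is oxidised in step 4.

Step 4
Reactants: 5 vinyl carbinol (C2 epimers)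
Product: 6 vinyl ketone (compound 4 with CHO converted to C(=O)CH=CH2)
Conditions: Dess–Martin periodinane, NaHCO3, CH2Cl2, 0 °C
Reagents that add atoms: none
Why: Dess–Martin oxidation of an allylic alcohol; C1 is quaternary, so neither epimerisation nor β-elimination of the silyloxy group can occur.

Step 5
Reactants: 6 vinyl ketone
Product: 7 (2S)-allylic alcohol (compound 4 with CHO converted to (S)-CH(OH)CH=CH2)
Conditions: (R)-2-methyl-CBS-oxazaborolidine (0.3 equiv), catecholborane, toluene, −78 °C
Reagents that add atoms: none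
Why: CBS reduction, in which the ketone binds with the large quaternary C1 away from boron and the small vinyl group toward it, so the (R)-catalyst should deliver hydride to the face giving the 2S carbinol.

Step 6
Reactants: 7 (2S)-allylic alcohol
Product: 8 C2 tert-butyldimethylsilyl ether of 7
Conditions: t-BuMe2SiOTf, 2,6-lutidine, CH2Cl2, −78 °C to 0 °C
Reagents that add atoms: tert-butyldimethylsilyl trifluoromethanesulfonate, CC(C)(C)[Si](C)(C)OS(=O)(=O)C(F)(F)F
Why: Silylation of a hindered secondary alcohol with a silyl triflate, done at once so that the free C2 hydroxyl cannot lactonise onto the C9 ester.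

Step 7
Reactants: 8 C2 tert-butyldimethylsilyl ether of 7
Product: 9 C14 alcohol (8 without the triethylsilyl group)
Conditions: PPTS (0.2 equiv), EtOH, 0 °C to rt
Reagents that add atoms: none
Why: Acid-catalysed ethanolysis should cleave the triethylsilyl ether far faster than the hindered tert-butyldimethylsilyl ether (selective desilylation), and ethanol cannot scramble the ethyl ester.

Step 8
Reactants: 9 C14 alcohol
Product: 10 12,13-epoxide of 9 (epoxide oxygen cis to the C14 hydroxyl)
Conditions: mCPBA, NaHCO3, CH2Cl2, 0 °C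
Reagents that add atoms: 3-chloroperoxybenzoic acid, OOC(=O)c1cccc(Cl)c1
Why: Hydroxyl-directed peracid epoxidation delivers oxygen syn to the allylic C14 hydroxyl, and the cis-disubstituted ring alkene should react well before the vinyl group next to the silyloxy carbon.

Step 9
Reactants: 10 12,13-epoxide of 9
Product: 13 allylic cis-13,14-diol (C11=C12 alkene; 13-OH cis to 14-OH), via hydroxy selenide 11 (not isolated), via selenoxide 12 (not isolated)
Conditions: (PhSe)2, NaBH4, EtOH, 70 °C; then H2O2 (30%), pyridine, THF, 0 °C to rt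
Reagents that add atoms: none
Why: Epoxide-to-allylic-alcohol transposition: the selenolate should open the epoxide at C12 (remote from the carbinol, trans-diaxial), and the selenoxide eliminates syn with H-11 instead of toward the carbinol carbon C13, so the retained epoxide oxygen becomes the C13 hydroxyl cis to the C14 hydroxyl.

Step 10
Reactants: 13 allylic cis-13,14-diol
Product: 14 13,14-acetonide of 13
Conditions: Me2C(OMe)2, PPTS (cat.), CH2Cl2, rt
Reagents that add atoms: 2,2-dimethoxypropane, COC(C)(C)OC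
Why: Acetal exchange on a cis-1,2-diol gives the five-membered isopropylidene acetal (acetonide formation).

Step 11
Reactants: 14 13,14-acetonide of 13
Product: 15 primary alcohol (C9 ester reduced to CH2OH)
Conditions: i-Bu2AlH, CH2Cl2, −78 °C to 0 °C
Reagents that add atoms: none
Why: Standard aluminium hydride reduction of the ester, tolerated by the silyl ether, acetonide and alkenes.

Step 12
Reactants: 15 primary alcohol
Product: 16 primary iodide (C9H2I)
Conditions: I2, PPh3, imidazole, CH2Cl2, 0 °C to rt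
Reagents that add atoms: iodine, II
Why: Appel-type iodination of a primary alcohol through the alkoxyphosphonium salt.

Step 13
Reactants: 16 primary iodide; 17 ethyl (E)-3-iodo-2-methylprop-2-enoate
Product: 20 (E)-enoate (C9H2–C8H=C17(CH3)–C19O2Et arm on C10), via alkyllithium 18 (not isolated), via alkylzinc chloride 19 (not isolated)
Conditions: t-BuLi (2.1 equiv), Et2O, −78 °C; ZnCl2, THF, −78 °C to rt; then 17, Pd(PPh3)4 (5 mol %), rt
Reagents that add atoms: none
Why: Iodine–lithium exchange and transmetalation to zinc at −78 °C (before the 5-hexenyllithium can cyclise onto the vinyl group), then Negishi coupling with retention of the E geometry of the vinyl iodide.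

Step 14
Reactants: 21 but-2-yn-1-ol
Product: 23 (Z)-3-iodobut-2-en-1-ol, via cyclic alkenylaluminate 22 (not isolated)
Conditions: NaAlH2(OCH2CH2OCH3)2, THF, 0 °C to rt; then I2, −78 °C to 0 °C
Reagents that add atoms: iodine, II
Why: Alkoxide-directed trans-hydroalumination of the propargylic alcohol places aluminium on C3 cis to CH2O, and iodinolysis with retention gives the Z-vinyl iodide.

Step 15
Reactants: 20 (E)-enoate; 23 (Z)-3-iodobut-2-en-1-ol
Product: 25 (Z)-allylic alcohol (C7H2OH; Z-C5=C6 joined to C4), via B-alkyl-9-BBN 24 (not isolated)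
Conditions: 9-BBN, THF, rt; then 23, PdCl2(dppf) (5 mol %), AsPh3, Cs2CO3, DMF–H2O, rt
Reagents that add atoms: none
Why: 9-BBN hydroborates only the terminal vinyl group (boron on C4), and B-alkyl Suzuki–Miyaura coupling proceeds with retention at the vinyl iodide, giving the Z trisubstituted C5=C6 alkene.

Step 16
Reactants: 25 (Z)-allylic alcohol
Product: 26 (Z)-allylic chloride (C7H2Cl)
Conditions: NCS, Me2S, CH2Cl2, −20 °C to 0 °C
Reagents that add atoms: N-chlorosuccinimide, O=C1CCC(=O)N1Cl
Why: Corey–Kim chlorination converts a primary allylic alcohol into the chloride without allylic transposition or loss of Z geometry.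

Step 17
Reactants: 26 (Z)-allylic chloride
Product: 27 chloro alcohol with C19D2OH (enoate reduced)
Conditions: LiAlD4, Et2O, −78 °C to −30 °C
Reagents that add atoms: lithium aluminium deuteride, [Li+].[2H][Al-]([2H])([2H])[2H]
Why: 1,2-Reduction of the enoate at low temperature should leave the allylic chloride untouched; the two deuterium atoms at C19 steer the lithiation of step 19 and are lost when C19 becomes the lactone carbonyl in step 21.

Step 18
Reactants: 27 chloro alcohol with C19D2OH
Product: 29 thirteen-membered bis-allylic ether (C7H2–O–C19D2; Z-C5=C6; E-C8=C17; C2 silyl ether; 13,14-acetonide), via sodium alkoxide 28 (not isolated)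
Conditions: NaH, 15-crown-5 (cat.), THF, 45 °C, slow addition to 0.003 M
Reagents that add atoms: none
Why: Intramolecular Williamson etherification of a primary allylic chloride under high dilution, a ring closure known for thirteen-membered bis-allylic ethers, with both alkene geometries untouched under basic SN2 conditions.

Step 19
Reactants: 29 thirteen-membered bis-allylic ether
Product: 31 ten-membered (7R,8S)-alcohol with a dideuterio-isopropenyl group on C8, via C7-lithio ether 30 (not isolated)
Conditions: s-BuLi (1.5 equiv), THF, −78 °C, then −78 °C to −30 °C; aq. NH4Cl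
Reagents that add atoms: none
Why: s-BuLi removes a proton from C7 (allylic and α to oxygen) and the α-oxyallyllithium 30 undergoes a suprafacial [2,3]-Wittig shift through a five-membered envelope transition state (C7, O, C19, C17, C8), forming C7–C8, breaking O–C19 and moving the alkene to C17=C19. The closest known reaction is the [2,3]-Wittig ring contraction of thirteen-membered bis-allylic ethers to ten-membered homoallylic alcohols. The ten-membered carbocycle arises by contraction of the ether ring, C7 bonding to C8 across the ring while O, C19 and C17 leave it, not by an end-to-end cyclisation. C8 is set relative to C7 by the E geometry of C8=C17 together with an exo placement of the C6 vinyl group on the envelope (trans, 7R*,8S*), and the absolute sense is set by the C1/C10 ring fusion, whose trans-disposed arms are expected to expose one face of the C8=C17 plane to the ether bridge; this facial sense is an expectation and not secured by analogy, and C8 becomes trigonal later. The step needs lithiation at C7 and not at C19: the C19 deuterium atoms slow the competing deprotonation by a primary kinetic isotope effect and a C19 anion could only bond to the fully substituted C5, while −78 °C keeps the Z geometry of C5=C6 in the allyl anion and suppresses the [1,2]-shift.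

Step 20
Reactants: 31 ten-membered (7R,8S)-alcohol
Product: 33 7,19-diol (C17 epimers; C19D2OH), via bis(boryl) intermediate 32 (not isolated)
Conditions: 9-BBN (3 equiv), THF, rt; then NaOH, H2O2, 0 °C
Reagents that add atoms: hydrogen peroxide, OO
Why: 9-BBN hydroborates the 1,1-disubstituted alkene anti-Markovnikov and leaves both trisubstituted alkenes alone; the new C17 centre is removed in step 22.

Step 21
Reactants: 33 7,19-diol
Product: 36 trans-fused γ-lactone (C7–O–C19(=O); C17 epimers), via hydroxy aldehyde 34 (not isolated), via lactol 35 (not isolated)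
Conditions: TEMPO (0.2 equiv), PhI(OAc)2 (3 equiv), CH2Cl2, rt
Reagents that add atoms: none
Why: Oxidative lactonisation of a 1,4-diol: the oxoammonium oxidant takes the primary alcohol first, the hydroxy aldehyde closes to the lactol, and this is oxidised on to the lactone, C19 losing both deuterium atoms.

Step 22
Reactants: 36 trans-fused γ-lactone
Product: 40 butenolide (C8=C17; C2 silyl ether; 13,14-acetonide), via lithium enolate 37 (not isolated), via C17 selenide 38 (not isolated), via selenoxide 39 (not isolated)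
Conditions: LDA, THF, −78 °C; PhSeBr, −78 °C; then H2O2 (30%), pyridine, CH2Cl2, 0 °C
Reagents that add atoms: none
Why: The lactone enolate should be selenenylated at C17 anti to C9 (cis to H-8), and selenoxide syn-elimination with H-8 gives the conjugated tetrasubstituted C8=C17 alkene, which removes the C8 and C17 stereocentres.

Step 23
Reactants: 40 butenolide
Product: 41 C2 alcohol (40 without the silyl group)
Conditions: HF·pyridine, pyridine, THF, 0 °C to rt
Reagents that add atoms: none
Why: Buffered fluoride desilylation cleaves the silyl ether without touching the acetonide or deprotonating the butenolide at C7.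

Step 24
Reactants: 41 C2 alcohol
Product: 42 C2 propionate
Conditions: (EtCO)2O, pyridine, DMAP (cat.), CH2Cl2, rt
Reagents that add atoms: propionic anhydride, CCC(=O)OC(=O)CC
Why: DMAP-catalysed acylation of the hindered secondary alcohol under weakly basic conditions that leave C7 untouched.

Step 25
Reactants: 42 C2 propionate
Product: 43 13,14-diol (acetonide removed)
Conditions: AcOH–H2O 4:1, 40 °C
Reagents that add atoms: none
Why: Mild acid hydrolysis of the isopropylidene acetal should leave the esters and the allylic lactone C7–O bond intact.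

Step 26
Reactants: 43 13,14-diol
Product: 44 target CNP0180501.3 (2-propionate 13,14-diacetate; 1R,2S,7R,10R,13R,14S; 5Z)
Conditions: Ac2O, pyridine, DMAP (cat.), CH2Cl2, rt
Reagents that add atoms: acetic anhydride, CC(=O)OC(C)=O
Why: Exhaustive acetylation of the two secondary hydroxyls completes the target.

**Compound list**
1 | (E)-pent-2-enal | CC/C=C/C=O | starting material
2 | (1E,3E)-1-(triethylsilyloxy)penta-1,3-diene | C/C=C/C=C/O[Si](CC)(CC)CC | intermediate
3 | ethyl (E)-3-methyl-4-oxobut-2-enoate | CCOC(=O)/C=C(\C)C=O | starting material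
4 | ethyl (1R,2S,5R,6S)-6-formyl-2,6-dimethyl-5-(triethylsilyloxy)cyclohex-3-ene-1-carboxylate | O=C[C@]1(C)[C@H](O[Si](CC)(CC)CC)C=C[C@H](C)[C@H]1C(=O)OCC | intermediate
5 | vinyl carbinol, C2 epimers (4 with CH(OH)CH=CH2 in place of CHO) | C=CC(O)[C@]1(C)[C@H](O[Si](CC)(CC)CC)C=C[C@H](C)[C@H]1C(=O)OCC | intermediate
6 | vinyl ketone (4 with C(=O)CH=CH2 in place of CHO) | C=CC(=O)[C@]1(C)[C@H](O[Si](CC)(CC)CC)C=C[C@H](C)[C@H]1C(=O)OCC | intermediate
7 | (2S)-allylic alcohol | C=C[C@H](O)[C@]1(C)[C@H](O[Si](CC)(CC)CC)C=C[C@H](C)[C@H]1C(=O)OCC | intermediate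
8 | C2 tert-butyldimethylsilyl ether of 7 | C=C[C@H](O[Si](C)(C)C(C)(C)C)[C@]1(C)[C@H](O[Si](CC)(CC)CC)C=C[C@H](C)[C@H]1C(=O)OCC | intermediate
9 | C14 alcohol | C=C[C@H](O[Si](C)(C)C(C)(C)C)[C@]1(C)[C@H](O)C=C[C@H](C)[C@H]1C(=O)OCC | intermediate
10 | 12,13-epoxide cis to the C14 hydroxyl | C=C[C@H](O[Si](C)(C)C(C)(C)C)[C@]1(C)[C@H](O)[C@@H]2O[C@@H]2[C@H](C)[C@H]1C(=O)OCC | intermediate
11 | hydroxy selenide (C12 SePh trans to 13-OH) | C=C[C@H](O[Si](C)(C)C(C)(C)C)[C@]1(C)[C@H](O)[C@H](O)[C@@H]([Se]c2ccccc2)[C@H](C)[C@H]1C(=O)OCC | intermediate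
12 | selenoxide of 11 | C=C[C@H](O[Si](C)(C)C(C)(C)C)[C@]1(C)[C@H](O)[C@H](O)[C@@H]([Se](=O)c2ccccc2)[C@H](C)[C@H]1C(=O)OCC | intermediate
13 | allylic cis-13,14-diol with C11=C12 | C=C[C@H](O[Si](C)(C)C(C)(C)C)[C@]1(C)[C@H](O)[C@H](O)C=C(C)[C@H]1C(=O)OCC | intermediate
14 | 13,14-acetonide ester | C=C[C@H](O[Si](C)(C)C(C)(C)C)[C@]1(C)[C@@H]2OC(C)(C)O[C@@H]2C=C(C)[C@H]1C(=O)OCC | intermediate
15 | primary alcohol (C9H2OH) | C=C[C@H](O[Si](C)(C)C(C)(C)C)[C@]1(C)[C@@H]2OC(C)(C)O[C@@H]2C=C(C)[C@H]1CO | intermediate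
16 | primary iodide (C9H2I) | C=C[C@H](O[Si](C)(C)C(C)(C)C)[C@]1(C)[C@@H]2OC(C)(C)O[C@@H]2C=C(C)[C@H]1CI | intermediate
17 | ethyl (E)-3-iodo-2-methylprop-2-enoate | CCOC(=O)/C(C)=C/I | starting material
18 | alkyllithium from 16 | C=C[C@H](O[Si](C)(C)C(C)(C)C)[C@]1(C)[C@@H]2OC(C)(C)O[C@@H]2C=C(C)[C@H]1C[Li] | intermediate
19 | alkylzinc chloride from 18 | C=C[C@H](O[Si](C)(C)C(C)(C)C)[C@]1(C)[C@@H]2OC(C)(C)O[C@@H]2C=C(C)[C@H]1C[Zn]Cl | intermediate
20 | (E)-enoate | C=C[C@H](O[Si](C)(C)C(C)(C)C)[C@]1(C)[C@@H]2OC(C)(C)O[C@@H]2C=C(C)[C@H]1C/C=C(\C)C(=O)OCC | intermediate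
21 | but-2-yn-1-ol | CC#CCO | starting material
22 | cyclic alkenylaluminate (sodium salt) | CC1=CCO[Al-]1(OCCOC)OCCOC.[Na+] | intermediate
23 | (Z)-3-iodobut-2-en-1-ol | C/C(I)=C/CO | intermediate
24 | B-alkyl-9-BBN from 20 | B1(CC[C@H](O[Si](C)(C)C(C)(C)C)[C@]3(C)[C@@H]4OC(C)(C)O[C@@H]4C=C(C)[C@H]3C/C=C(\C)C(=O)OCC)C2CCCC1CCC2 | intermediate
25 | (Z)-allylic alcohol (C7H2OH) | OC/C=C(C)\CC[C@H](O[Si](C)(C)C(C)(C)C)[C@]1(C)[C@@H]2OC(C)(C)O[C@@H]2C=C(C)[C@H]1C/C=C(\C)C(=O)OCC | intermediate
26 | (Z)-allylic chloride (C7H2Cl) | ClC/C=C(C)\CC[C@H](O[Si](C)(C)C(C)(C)C)[C@]1(C)[C@@H]2OC(C)(C)O[C@@H]2C=C(C)[C@H]1C/C=C(\C)C(=O)OCC | intermediate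
27 | chloro alcohol with C19D2OH | ClC/C=C(C)\CC[C@H](O[Si](C)(C)C(C)(C)C)[C@]1(C)[C@@H]2OC(C)(C)O[C@@H]2C=C(C)[C@H]1C/C=C(\C)C([2H])([2H])O | intermediate
28 | sodium alkoxide of 27 | [Na+].ClC/C=C(C)\CC[C@H](O[Si](C)(C)C(C)(C)C)[C@]1(C)[C@@H]2OC(C)(C)O[C@@H]2C=C(C)[C@H]1C/C=C(\C)C([2H])([2H])[O-] | intermediate
29 | thirteen-membered bis-allylic ether (key-step precursor) | CC(C)(C)[Si](C)(C)O[C@H]1CC/C(C)=C\COC([2H])([2H])/C(C)=C/C[C@@H]2C(C)=C[C@H]3OC(C)(C)O[C@H]3[C@@]12C | intermediate
30 | C7-lithio ether | CC(C)(C)[Si](C)(C)O[C@H]1CC/C(C)=C\C([Li])OC([2H])([2H])/C(C)=C/C[C@@H]2C(C)=C[C@H]3OC(C)(C)O[C@H]3[C@@]12C | intermediate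
31 | ten-membered (7R,8S)-alcohol with C8 dideuterio-isopropenyl group (key-step product) | CC(C)(C)[Si](C)(C)O[C@H]1CC/C(C)=C\[C@@H](O)[C@H](C(C)=C([2H])[2H])C[C@@H]2C(C)=C[C@H]3OC(C)(C)O[C@H]3[C@@]12C | intermediate
32 | bis(boryl) intermediate (O–B at C7, C–B at C19) | CC(C)(C)[Si](C)(C)O[C@H]1CC/C(C)=C\[C@@H](OB4C5CCCC4CCC5)[C@H](C(C)C([2H])([2H])B6C7CCCC6CCC7)C[C@@H]2C(C)=C[C@H]3OC(C)(C)O[C@H]3[C@@]12C | intermediate
33 | 7,19-diol (C7/C8 as in 31; C17 epimers) | CC(C)(C)[Si](C)(C)O[C@H]1CC/C(C)=C\[C@@H](O)[C@H](C(C)C([2H])([2H])O)C[C@@H]2C(C)=C[C@H]3OC(C)(C)O[C@H]3[C@@]12C | intermediate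
34 | hydroxy aldehyde | CC(C)(C)[Si](C)(C)O[C@H]1CC/C(C)=C\[C@@H](O)[C@H](C(C)C([2H])=O)C[C@@H]2C(C)=C[C@H]3OC(C)(C)O[C@H]3[C@@]12C | intermediate
35 | lactol | CC(C)(C)[Si](C)(C)O[C@H]1CC/C(C)=C\[C@H]2OC([2H])(O)C(C)[C@@H]2C[C@@H]3C(C)=C[C@H]4OC(C)(C)O[C@H]4[C@@]13C | intermediate
36 | trans-fused γ-lactone (H-7 and H-8 trans; C17 epimers) | CC(C)(C)[Si](C)(C)O[C@H]1CC/C(C)=C\[C@H]2OC(=O)C(C)[C@@H]2C[C@@H]3C(C)=C[C@H]4OC(C)(C)O[C@H]4[C@@]13C | intermediate
37 | lithium enolate of 36 | CC(C)(C)[Si](C)(C)O[C@H]1CC/C(C)=C\[C@H]2OC(O[Li])=C(C)[C@@H]2C[C@@H]3C(C)=C[C@H]4OC(C)(C)O[C@H]4[C@@]13C | intermediate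
38 | C17 selenide (SePh cis to H-8) | CC(C)(C)[Si](C)(C)O[C@H]1CC/C(C)=C\[C@H]2OC(=O)[C@@](C)([Se]c5ccccc5)[C@@H]2C[C@@H]3C(C)=C[C@H]4OC(C)(C)O[C@H]4[C@@]13C | intermediate
39 | selenoxide of 38 | CC(C)(C)[Si](C)(C)O[C@H]1CC/C(C)=C\[C@H]2OC(=O)[C@@](C)([Se](=O)c5ccccc5)[C@@H]2C[C@@H]3C(C)=C[C@H]4OC(C)(C)O[C@H]4[C@@]13C | intermediate
40 | butenolide (C2 silyl ether, 13,14-acetonide) | CC(C)(C)[Si](C)(C)O[C@H]1CC/C(C)=C\[C@H]2OC(=O)C(C)=C2C[C@@H]3C(C)=C[C@H]4OC(C)(C)O[C@H]4[C@@]13C | intermediate
41 | C2 alcohol | O[C@H]1CC/C(C)=C\[C@H]2OC(=O)C(C)=C2C[C@@H]3C(C)=C[C@H]4OC(C)(C)O[C@H]4[C@@]13C | intermediate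
42 | C2 propionate (13,14-acetonide) | CCC(=O)O[C@H]1CC/C(C)=C\[C@H]2OC(=O)C(C)=C2C[C@@H]3C(C)=C[C@H]4OC(C)(C)O[C@H]4[C@@]13C | intermediate
43 | C2 propionate 13,14-diol | CCC(=O)O[C@H]1CC/C(C)=C\[C@H]2OC(=O)C(C)=C2C[C@@H]3C(C)=C[C@@H](O)[C@@H](O)[C@@]13C | intermediate
44 | CNP0180501.3 | CCC(=O)O[C@H]1CC/C(C)=C\[C@H]2OC(=O)C(C)=C2C[C@@H]2C(C)=C[C@@H](OC(C)=O)[C@@H](OC(C)=O)[C@@]12C | target

**Step count**
Total: 26 steps. Longest linear sequence: 25 steps (steps 1–13 and 15–26, from (E)-pent-2-enal); step 14 prepares the vinyl iodide separately.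

**Steps most likely to fail**

1. Step 19. The carbanion may close on the other face of the C8=C17 alkene, so that the trans pair of centres is formed with the opposite sense at C7 and C8; this is the least predictable point of the route. The fallback sets out from 29 and accepts that outcome. The same lithiation then gives the (7S,8R)-alcohol F1, which is hydroborated and oxidised as in step 20 to the 7,19-diol F2 and lactonised as in step 21 to the trans-lactone F3 (epimeric with 36 at C7 and C8). LiOH in THF–H2O opens F3 to the hydroxy acid F4, and Mitsunobu lactonisation (PPh3, diisopropyl azodicarboxylate, toluene, 0 °C) closes the ring again with inversion at C7 to the cis-lactone F5, which has the C7 configuration of 36. Selenenylation and selenoxide elimination as in step 22 erase C8 and return the route at 40.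

2. Step 2. Silyl transfer from the dienol ether to the activated aldehyde, or erosion of facial selectivity under the cationic boron catalyst, may outrun clean cycloaddition. The fallback sets out from 2 and 3 and runs the cycloaddition thermally (toluene, 80 °C, no catalyst), giving 4 together with its enantiomer F6. Steps 3 and 4 carry the racemate on through the mirror-image carbinols F7 to the mirror-image ketone F8 alongside 6. The CBS reduction of step 5 then turns the two enantiomeric ketones into diastereomers, 7 and the 2S alcohol of the mirror-image ring series F9, which are separated by chromatography; the route is rejoined at 7.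

3. Step 22. The selenoxide may eliminate toward the C18 methyl hydrogens instead of H-8, which is the usual course when the selenium ends up trans to the ring hydrogen in trans-fused lactones. The fallback sets out from 36 and takes the exocyclic product of the same sequence, the α-methylene lactone F10, on to the conjugated isomer by metal-hydride alkene isomerisation (RhH(CO)(PPh3)3, 5 mol %, toluene, 80 °C); it returns at 40.

**Further compounds**
F1 | step 19 | (7S,8R)-alcohol, epimer of 31 at C7 and C8 | CC(C)(C)[Si](C)(C)O[C@H]1CC/C(C)=C\[C@H](O)[C@@H](C(C)=C([2H])[2H])C[C@@H]2C(C)=C[C@H]3OC(C)(C)O[C@H]3[C@@]12C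
F2 | step 19 | 7,19-diol from F1 | CC(C)(C)[Si](C)(C)O[C@H]1CC/C(C)=C\[C@H](O)[C@@H](C(C)C([2H])([2H])O)C[C@@H]2C(C)=C[C@H]3OC(C)(C)O[C@H]3[C@@]12C
F3 | step 19 | trans-lactone epimeric with 36 at C7 and C8 | CC(C)(C)[Si](C)(C)O[C@H]1CC/C(C)=C\[C@@H]2OC(=O)C(C)[C@H]2C[C@@H]3C(C)=C[C@H]4OC(C)(C)O[C@H]4[C@@]13C
F4 | step 19 | hydroxy acid from F3 | CC(C)(C)[Si](C)(C)O[C@H]1CC/C(C)=C\[C@H](O)[C@@H](C(C)C(=O)O)C[C@@H]2C(C)=C[C@H]3OC(C)(C)O[C@H]3[C@@]12C
F5 | step 19 | cis-lactone (C7 as in 36, C8 epimeric) | CC(C)(C)[Si](C)(C)O[C@H]1CC/C(C)=C\[C@H]2OC(=O)C(C)[C@H]2C[C@@H]3C(C)=C[C@H]4OC(C)(C)O[C@H]4[C@@]13C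
F6 | step 2 | enantiomer of 4 | O=C[C@@]1(C)[C@@H](O[Si](CC)(CC)CC)C=C[C@@H](C)[C@@H]1C(=O)OCC
F7 | step 2 | enantiomeric series of carbinols 5 | C=CC(O)[C@@]1(C)[C@@H](O[Si](CC)(CC)CC)C=C[C@@H](C)[C@@H]1C(=O)OCC
F8 | step 2 | enantiomer of 6 | C=CC(=O)[C@@]1(C)[C@@H](O[Si](CC)(CC)CC)C=C[C@@H](C)[C@@H]1C(=O)OCC
F9 | step 2 | (2S)-allylic alcohol of the mirror-image ring series | C=C[C@H](O)[C@@]1(C)[C@@H](O[Si](CC)(CC)CC)C=C[C@@H](C)[C@@H]1C(=O)OCC
F10 | step 22 | α-methylene lactone (C17=CH2) | CC(C)(C)[Si](C)(C)O[C@H]1CC/C(C)=C\[C@H]2OC(=O)C(=C)[C@@H]2C[C@@H]3C(C)=C[C@H]4OC(C)(C)O[C@H]4[C@@]13C
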